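**Assumption:** the target has no stereocentre and no stereogenic double bond, so it is achiral and there is no enantiomer to select; the route makes the compound exactly as drawn.

## Retrosynthetic overview

1. The ring A–CH2–ring C bond is cut last, to a 2-hydroxy-6-methoxybenzaldehyde and 4-hydroxyphenylboronic acid. They are joined by the proposed amine-catalysed reductive Petasis arylation; the aldehyde carbon fixes the site between OH and OMe.
2. The OH/OMe difference on ring A comes from a symmetric 2,6-dimethoxybenzaldehyde by chelation-controlled mono-demethylation with BCl3, which also removes the ring B benzyl ether.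
3. The CH2–CH2 bridge is cut at ring A: 4-bromo-2,6-dimethoxybenzaldehyde plus the 9-BBN adduct of 2-(benzyloxy)styrene (B-alkyl Suzuki–Miyaura). The styrene comes from 2-(benzyloxy)benzaldehyde by Wittig methylenation.
4. No ring is formed in the route. Rings B, A and C are bought as benzene derivatives and joined in the order B–A (bridge), then A–C (methylene).

## Route

Step 1
Reactants: 1 2-(benzyloxy)benzaldehyde
Product: 2 1-(benzyloxy)-2-ethenylbenzene
Conditions: Ph3PCH3Br (1.2 equiv), KOtBu (1.2 equiv), THF, 0 °C to rt
Reagents that add atoms: methyltriphenylphosphonium bromide, C[P+](c1ccccc1)(c1ccccc1)c1ccccc1.[Br-]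
Why: Wittig methylenation of a non-enolisable aryl aldehyde with the unstabilised methylide is fast and leaves the benzyl ether untouched; no stereocentre is formed.

Step 2
Reactants: 2 1-(benzyloxy)-2-ethenylbenzene, 3 4-bromo-2,6-dimethoxybenzaldehyde
Product: 5 4-{2-[2-(benzyloxy)phenyl]ethyl}-2,6-dimethoxybenzaldehyde, via 9-{2-[2-(benzyloxy)phenyl]ethyl}-9-borabicyclo[3.3.1]nonane 4 (not isolated)
Conditions: 2 (1.3 equiv), 9-BBN (0.5 M in THF, 1.25 equiv), 0 °C to rt, 4 h; then 3 M aq K3PO4 (3 equiv), 3 (1.0 equiv), PdCl2(dppf) (3 mol %), THF–DMF, 60 °C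
Reagents that add atoms: none
Why: Anti-Markovnikov hydroboration of the styrene with 9-BBN puts boron on the terminal carbon, and B-alkyl Suzuki–Miyaura coupling with the unhindered, para-formyl-activated aryl bromide forms the saturated CH2–CH2 bridge directly; the aldehyde, OMe and OBn groups tolerate aqueous phosphate, and the styrene is kept in excess over 9-BBN so no B–H is left to reduce the aldehyde.

Step 3
Reactants: 5 4-{2-[2-(benzyloxy)phenyl]ethyl}-2,6-dimethoxybenzaldehyde
Product: 6 2-hydroxy-4-[2-(2-hydroxyphenyl)ethyl]-6-methoxybenzaldehyde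
Conditions: BCl3 (1 M in CH2Cl2, 3.5 equiv), pentamethylbenzene (3 equiv), CH2Cl2, −78 °C then 0 °C; MeOH, aq NaHCO3
Reagents that add atoms: none
Why: BCl3 cleaves the aryl benzyl ether at −78 °C (Lewis-acid debenzylation, benzyl cation trapped by pentamethylbenzene) and, through the six-membered chelate with the formyl oxygen, removes only one of the two equivalent ortho-methoxy groups (chelation-controlled mono-O-demethylation), because the aryloxyboron chelate that results deactivates the second OMe.

Step 4
Reactants: 6 2-hydroxy-4-[2-(2-hydroxyphenyl)ethyl]-6-methoxybenzaldehyde, 7 4-hydroxyphenylboronic acid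
Product: 10 2-[(4-hydroxyphenyl)methyl]-5-[2-(2-hydroxyphenyl)ethyl]-3-methoxyphenol, via 2-[(4-hydroxyphenyl)(morpholin-4-yl)methyl]-5-[2-(2-hydroxyphenyl)ethyl]-3-methoxyphenol 8 (not isolated), via 6-[(4-hydroxyphenyl)methylidene]-3-[2-(2-hydroxyphenyl)ethyl]-5-methoxycyclohexa-2,4-dien-1-one 9 (not isolated)
Conditions: 7 (1.5 equiv), morpholine (20 mol %), Hantzsch ester (1.3 equiv, added over 6 h), HFIP–PhMe 1:2, 55 °C, N2
Reagents that add atoms: none
Why: Proposed new method: amine-catalysed reductive Petasis arylation, in which morpholine condenses with salicylaldehyde 6 to an o-hydroxy iminium, the neighbouring phenol binds boronic acid 7 as an ate complex that delivers the 4-hydroxyphenyl group intramolecularly to the iminium carbon (so the C–C bond can only form between OH and OMe) to give Mannich base 8, 8 loses morpholine (retro-Mannich, helped by HFIP and the OH/OMe donors) to quinone methide 9, and 9 is reduced irreversibly at its exocyclic carbon by the Hantzsch ester with rearomatisation, which frees the amine for turnover and gives target 10 without a stereocentre; slow addition of the hydride donor keeps direct iminium reduction behind the intramolecular aryl transfer; the closest known reaction types are the stoichiometric Petasis borono-Mannich reaction of salicylaldehydes and the Hantzsch-ester transfer hydrogenation of o-quinone methides generated in situ.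

## Compound list

1 | 2-(benzyloxy)benzaldehyde | O=Cc1ccccc1OCc1ccccc1 | starting material
2 | 1-(benzyloxy)-2-ethenylbenzene | C=Cc1ccccc1OCc1ccccc1 | intermediate
3 | 4-bromo-2,6-dimethoxybenzaldehyde | COc1cc(Br)cc(OC)c1C=O | starting material
4 | 9-{2-[2-(benzyloxy)phenyl]ethyl}-9-borabicyclo[3.3.1]nonane (not isolated) | C(Cc1ccccc1OCc1ccccc1)B1C2CCCC1CCC2 | intermediate
5 | 4-{2-[2-(benzyloxy)phenyl]ethyl}-2,6-dimethoxybenzaldehyde | COc1cc(CCc2ccccc2OCc2ccccc2)cc(OC)c1C=O | intermediate
6 | 2-hydroxy-4-[2-(2-hydroxyphenyl)ethyl]-6-methoxybenzaldehyde | COc1cc(CCc2ccccc2O)cc(O)c1C=O | intermediate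
7 | 4-hydroxyphenylboronic acid | OB(O)c1ccc(O)cc1 | starting material
8 | 2-[(4-hydroxyphenyl)(morpholin-4-yl)methyl]-5-[2-(2-hydroxyphenyl)ethyl]-3-methoxyphenol (not isolated, racemic, transient stereocentre) | COc1cc(CCc2ccccc2O)cc(O)c1C(c1ccc(O)cc1)N1CCOCC1 | intermediate
9 | 6-[(4-hydroxyphenyl)methylidene]-3-[2-(2-hydroxyphenyl)ethyl]-5-methoxycyclohexa-2,4-dien-1-one (not isolated, alkene geometry not defined) | COC1=CC(CCc2ccccc2O)=CC(=O)C1=Cc1ccc(O)cc1 | intermediate
10 | 2-[(4-hydroxyphenyl)methyl]-5-[2-(2-hydroxyphenyl)ethyl]-3-methoxyphenol (achiral) | COc1cc(CCc2ccccc2O)cc(O)c1Cc1ccc(O)cc1 | target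

## Step count and risks

Total step count: 4. Longest linear sequence: 4 steps (1 → 2 → 5 → 6 → 10).

The three steps most likely to fail:

**Step 4 (the proposed new step).** The cycle may stall at Mannich base 8, or the hydride donor may reduce the iminium before aryl transfer and give a 2-methylphenol by-product. The fallback uses known chemistry, sets out from 6 and comes back at 10. Compound 6 is treated with 4-(benzyloxy)phenylmagnesium bromide (3.5 equiv, two of them used up by the phenols; THF, 0 °C to rt). This Grignard addition gives the diaryl carbinol 2-{[4-(benzyloxy)phenyl](hydroxy)methyl}-5-[2-(2-hydroxyphenyl)ethyl]-3-methoxyphenol F1, racemic and used crude because it ionises easily. F1 is then hydrogenated (H2 1 atm, 10% Pd/C, MeOH, trace HCl), which cleaves the benzyl ether and the doubly activated benzylic C–OH bond in one operation and gives 10.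

**Step 3.** The benzyl cation may alkylate the electron-rich rings, or demethylation may be incomplete or go too far on the advanced intermediate. The fallback separates the two events and changes their order; it sets out from 3 and comes back at 6. Compound 3 is mono-demethylated first (BCl3 1.2 equiv, CH2Cl2, −78 to 0 °C) to 4-bromo-2-hydroxy-6-methoxybenzaldehyde F2. F2 is coupled with borane 4 under the step 2 conditions with one more equivalent of base to give 4-{2-[2-(benzyloxy)phenyl]ethyl}-2-hydroxy-6-methoxybenzaldehyde F3. The benzyl ether of F3 is then removed by hydrogenolysis (H2 1 atm, 10% Pd/C, EtOAc, rt, stopped after one equivalent of H2; the hydrogen-bonded, electron-rich aldehyde is reduced much more slowly) to give 6.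

**Step 2.** Residual B–H may reduce the aldehyde, or the alkylborane may be lost by protodeboronation or β-hydride elimination. The fallback replaces the sp3–sp2 coupling by an sp2–sp2 coupling followed by reduction; it sets out from 3 (with 2) and comes back at 5. A Heck reaction of 3 with styrene 2 (Pd(OAc)2 2 mol %, P(o-tol)3, NaOAc, DMF, 110 °C) gives 4-{(E)-2-[2-(benzyloxy)phenyl]ethenyl}-2,6-dimethoxybenzaldehyde F4. The stilbene double bond of F4 is then hydrogenated selectively (H2 1 atm, 10% Pd/C poisoned with diphenyl sulfide, EtOAc, rt), conditions that leave aryl aldehydes and benzyl ethers intact, to give 5.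

## Further compounds

F1 | step 4 | 2-{[4-(benzyloxy)phenyl](hydroxy)methyl}-5-[2-(2-hydroxyphenyl)ethyl]-3-methoxyphenol (racemic) | COc1cc(CCc2ccccc2O)cc(O)c1C(O)c1ccc(OCc2ccccc2)cc1
F2 | step 3 | 4-bromo-2-hydroxy-6-methoxybenzaldehyde | COc1cc(Br)cc(O)c1C=O
F3 | step 3 | 4-{2-[2-(benzyloxy)phenyl]ethyl}-2-hydroxy-6-methoxybenzaldehyde | COc1cc(CCc2ccccc2OCc2ccccc2)cc(O)c1C=O
F4 | step 2 | 4-{(E)-2-[2-(benzyloxy)phenyl]ethenyl}-2,6-dimethoxybenzaldehyde | COc1cc(/C=C/c2ccccc2OCc2ccccc2)cc(OC)c1C=O
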